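**Retrosynthetic overview**
- Target 15 comes from its N11-Boc derivative 14 by carbamate cleavage.
- The central benzene ring (C4b, C5, C6, C6a, C11a, C11b) holds the C2=C3 bonds of both indoles (C11b=C4b and C11a=C6a) and the C5–C6 bis(methoxy) unit. It is cut at C6–C6a and C11a–C11b into the 3-(1,2-dimethoxyvinyl)indole 8 (4π) and the 3-bromo-2-nitroindole 12 (2π).
- This ring is the only one formed and it is formed last, by a polar [4+2] addition followed by loss of HBr and HNO2; both indole bicycles are bought as 6-chloroindole.
- Diene 8 comes from 6-chloroindole by C3 methoxyacetylation, N-Boc protection, enolate O-methylation and Boc removal; dienophile 12 comes from 6-chloroindole by C3 bromination, N-Boc protection and C2 lithiation/nitration.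

Key step: step 8

Remark on the chemistry: the target is achiral. The only stereogenic compound, cycloadduct 13, is racemic; its SMILES shows only the cis ring fusion (C6a–Br and C11a–NO2 on the same face), and C6 and C11b are left open because all four centres are lost in the same flask.

**Step 1**
Reactants: 1 6-chloro-1H-indole; 2 methoxyacetyl chloride
Product: 3 1-(6-chloro-1H-indol-3-yl)-2-methoxyethan-1-one
Conditions: Et2AlCl (1.5 equiv), CH2Cl2, 0 °C; then 2, 0 °C → rt; aq. NaHCO3 work-up
Reagents that add atoms: methoxyacetyl chloride (compound 2), COCC(=O)Cl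
Why: Friedel–Crafts acylation of an N–H indole with an acid chloride and Et2AlCl should go at C3, the most nucleophilic carbon, because the aluminium reagent activates the acid chloride and takes up HCl without N-acylation or acid-driven oligomerization.

**Step 2**
Reactants: 3 1-(6-chloro-1H-indol-3-yl)-2-methoxyethan-1-one; 4 di-tert-butyl dicarbonate
Product: 5 tert-butyl 6-chloro-3-(2-methoxyacetyl)indole-1-carboxylate
Conditions: Boc2O (1.2 equiv), DMAP (0.1 equiv), MeCN, rt
Reagents that add atoms: di-tert-butyl dicarbonate (compound 4), CC(C)(C)OC(=O)OC(=O)OC(C)(C)C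
Why: DMAP-catalysed N-acylation (carbamate protection) of the acidic N–H of a 3-acylindole should be clean, and it removes the N–H that would otherwise be methylated in step 3.

**Step 3**
Reactants: 5 tert-butyl 6-chloro-3-(2-methoxyacetyl)indole-1-carboxylate
Product: 7 tert-butyl 6-chloro-3-[(Z)-1,2-dimethoxyethenyl]indole-1-carboxylate, via potassium enolate 6 (not isolated)
Conditions: KN(SiMe3)2 (1.1 equiv), THF/DMPU, −78 °C; then Me2SO4 (1.5 equiv), −78 → 0 °C; aq. NH3 quench; Et3N-treated silica
Reagents that add atoms: dimethyl sulfate, COS(=O)(=O)OC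
Why: Enolate O-alkylation: the potassium enolate should form with O–K cis to the methoxy group (allylic strain against the indolyl group plus K–OMe contact), and the hard electrophile Me2SO4 in a dipolar aprotic medium should methylate oxygen with retention of that geometry, giving the Z enol ether.

**Step 4**
Reactants: 7 tert-butyl 6-chloro-3-[(Z)-1,2-dimethoxyethenyl]indole-1-carboxylate
Product: 8 6-chloro-3-[(Z)-1,2-dimethoxyethenyl]-1H-indole
Conditions: NaOMe (0.3 equiv), MeOH/THF, rt; aq. NaHCO3 work-up, no acid contact; used at once
Reagents that add atoms: none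
Why: Methoxide-catalysed methanolysis (transacylation) of an indole N-carbamate should free N–H under basic conditions that the acid-labile enol ether tolerates, and the N–H diene is the more electron-rich partner for step 8.

**Step 5**
Reactants: 1 6-chloro-1H-indole
Product: 9 3-bromo-6-chloro-1H-indole
Conditions: NBS (1.0 equiv), DMF, 0 °C, dark; aqueous work-up, crude carried on at once
Reagents that add atoms: N-bromosuccinimide, O=C1CCC(=O)N1Br
Why: Electrophilic aromatic bromination with NBS should take place only at C3, the most nucleophilic position of the indole.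

**Step 6**
Reactants: 9 3-bromo-6-chloro-1H-indole; 4 di-tert-butyl dicarbonate
Product: 10 tert-butyl 3-bromo-6-chloroindole-1-carboxylate
Conditions: Boc2O (1.2 equiv), DMAP (0.1 equiv), CH2Cl2, 0 °C → rt
Reagents that add atoms: di-tert-butyl dicarbonate (compound 4), CC(C)(C)OC(=O)OC(=O)OC(C)(C)C
Why: DMAP-catalysed N-acylation (carbamate protection) should stabilize the 3-bromoindole and install the group that acidifies and directs C2–H for step 7.

**Step 7**
Reactants: 10 tert-butyl 3-bromo-6-chloroindole-1-carboxylate
Product: 12 tert-butyl 3-bromo-6-chloro-2-nitroindole-1-carboxylate, via 2-lithioindole 11 (not isolated)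
Conditions: LiN(iPr)2 (1.1 equiv), THF, −78 °C; then cannula transfer into N2O4 (4 equiv), THF, −110 → −78 °C; aq. NaHCO3
Reagents that add atoms: dinitrogen tetroxide, O=[N+]([O-])[N+](=O)[O-]
Why: Directed lithiation then nitration of the organolithium with N2O4: the amide base should remove the C2 proton (flanked by the carbamate nitrogen and bromine) without bromine–lithium exchange, and inverse addition of 11 to excess N2O4 at very low temperature should give the C2-nitro compound, as is known for 2-lithio-N-Boc-indoles.

**Step 8**
Reactants: 8 6-chloro-3-[(Z)-1,2-dimethoxyethenyl]-1H-indole; 12 tert-butyl 3-bromo-6-chloro-2-nitroindole-1-carboxylate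
Product: 14 tert-butyl 2,9-dichloro-5,6-dimethoxy-12H-indolo[2,3-a]carbazole-11-carboxylate, via bromo nitro cycloadduct 13 (not isolated)
Conditions: 8 (1.3 equiv), 12 (1.0 equiv), 2,6-lutidine (3 equiv), 4 Å molecular sieves, ClCH2CH2Cl, rt → 70 °C, Ar, dark
Reagents that add atoms: none
Why: Proposed new method: the diene terminus C6 of 8, made nucleophilic by N12 through C11b=C4b and by the C5 methoxy group, should add to C3 of 12 (the carbon beta to the nitro group), and the C11a nitronate should then attack the indoleninium carbon C11b, so the central ring closes in a stepwise polar [4+2] sense, the second bond by a 6-exo-trig nitro-Mannich attack, to give 13. Adduct 13 carries a leaving group on each former dienophile carbon, so loss of bromide from C6a with the C6 proton and of nitrite from C11a with the C11b proton, both taken up by 2,6-lutidine, should give the benzene ring at the right oxidation level without an oxidant. The closest known reaction type is the Diels–Alder reaction of N-acyl 2- and 3-nitroindoles with oxygenated dienes, which gives carbazoles after loss of nitrous acid, together with the use of 3-vinylindoles as dienes; a 3-halo-2-nitroindole has not been used as the 2π partner, which is why the step is new. The four stereocentres of 13 (C6, C6a, C11a, C11b) are all destroyed on aromatization, so no stereocontrol is needed. The step needs regioselectivity (C6 to C6a, hence adjacent nitrogens), secured by matching the nucleophilic diene terminus with the nitro-beta carbon, and aromatization by loss of HBr and HNO2 and not of methanol, secured by the far better leaving groups bromide and nitrite as long as the medium stays free of acid. Should the zwitterion expel bromide before ring closure, the resulting 3-alkenyl-2-nitroindole is a 1,3,5-triene that can still reach 14 by 6π electrocyclization and loss of nitrous acid.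

**Step 9**
Reactants: 14 tert-butyl 2,9-dichloro-5,6-dimethoxy-12H-indolo[2,3-a]carbazole-11-carboxylate
Product: 15 borregomycin E (2,9-dichloro-5,6-dimethoxy-11,12-dihydroindolo[2,3-a]carbazole)
Conditions: CF3CO2H/CH2Cl2 (1:4), 0 °C → rt
Reagents that add atoms: none
Why: Acidolysis of a tert-butyl carbamate (loss of the tert-butyl cation as isobutene, then decarboxylation) should free N11–H, while the aryl chlorides, methyl ethers and carbazole core are inert to the acid.

**Compound list**
1 | 6-chloro-1H-indole | Clc1ccc2cc[nH]c2c1 | starting material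
2 | methoxyacetyl chloride | COCC(=O)Cl | starting material
3 | 1-(6-chloro-1H-indol-3-yl)-2-methoxyethan-1-one | COCC(=O)c1c[nH]c2cc(Cl)ccc12 | intermediate
4 | di-tert-butyl dicarbonate | CC(C)(C)OC(=O)OC(=O)OC(C)(C)C | starting material
5 | tert-butyl 6-chloro-3-(2-methoxyacetyl)indole-1-carboxylate | COCC(=O)c1cn(C(=O)OC(C)(C)C)c2cc(Cl)ccc12 | intermediate
6 | potassium (Z)-1-[1-(tert-butoxycarbonyl)-6-chloroindol-3-yl]-2-methoxyethen-1-olate (formed in the flask, not isolated) | CO/C=C(\[O-])c1cn(C(=O)OC(C)(C)C)c2cc(Cl)ccc12.[K+] | intermediate
7 | tert-butyl 6-chloro-3-[(Z)-1,2-dimethoxyethenyl]indole-1-carboxylate | CO/C=C(\OC)c1cn(C(=O)OC(C)(C)C)c2cc(Cl)ccc12 | intermediate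
8 | 6-chloro-3-[(Z)-1,2-dimethoxyethenyl]-1H-indole | CO/C=C(\OC)c1c[nH]c2cc(Cl)ccc12 | intermediate
9 | 3-bromo-6-chloro-1H-indole | Brc1c[nH]c2cc(Cl)ccc12 | intermediate
10 | tert-butyl 3-bromo-6-chloroindole-1-carboxylate | CC(C)(C)OC(=O)n1cc(Br)c2ccc(Cl)cc21 | intermediate
11 | tert-butyl 3-bromo-6-chloro-2-lithioindole-1-carboxylate (formed in the flask, not isolated) | [Li]c1c(Br)c2ccc(Cl)cc2n1C(=O)OC(C)(C)C | intermediate
12 | tert-butyl 3-bromo-6-chloro-2-nitroindole-1-carboxylate | CC(C)(C)OC(=O)n1c([N+](=O)[O-])c(Br)c2ccc(Cl)cc21 | intermediate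
13 | tert-butyl 6a-bromo-2,9-dichloro-5,6-dimethoxy-11a-nitro-6,6a,11a,11b-tetrahydro-12H-indolo[2,3-a]carbazole-11-carboxylate (C4b=C5 double bond; racemic, 6a-Br and 11a-NO2 cis, C6 and C11b unassigned; formed in the flask, not isolated) | COC1=C2c3ccc(Cl)cc3NC2[C@]4([N+](=O)[O-])N(C(=O)OC(C)(C)C)c3cc(Cl)ccc3[C@]4(Br)C1OC | intermediate
14 | tert-butyl 2,9-dichloro-5,6-dimethoxy-12H-indolo[2,3-a]carbazole-11-carboxylate | COc1c(OC)c2c3ccc(Cl)cc3n(C(=O)OC(C)(C)C)c2c2[nH]c3cc(Cl)ccc3c12 | intermediate
15 | borregomycin E (2,9-dichloro-5,6-dimethoxy-11,12-dihydroindolo[2,3-a]carbazole) | COc1c(OC)c2c3ccc(Cl)cc3[nH]c2c2[nH]c3cc(Cl)ccc3c12 | target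

**Totals**
Total step count: 9
Longest linear sequence: 6 steps (steps 1, 2, 3, 4, 8, 9); the dienophile arm is steps 5, 6, 7 and joins at step 8.

**Steps most likely to fail**

1. Step 8 (Proposed new method). The tetrasubstituted, bromine-bearing C2=C3 bond of 12 may add too slowly, so that diene 8 is consumed by hydrolysis or self-condensation. Alternatively the adduct may re-aromatize its indole by a hydrogen shift and then lose methanol instead of HBr and HNO2. The fallback uses known chemistry, sets out from 5 and 10 and returns at 15. Palladium-catalysed alpha-arylation of ketone 5 with bromide 10 (Pd2(dba)3 as zerovalent palladium source, Xantphos, K3PO4, toluene, 80 °C; the C–Br bond should react well before C–Cl) should form the C6–C6a bond and give racemic di-tert-butyl 3,3'-(1-methoxy-2-oxoethane-1,2-diyl)bis(6-chloroindole-1-carboxylate) F1. O-Methylation of its potassium enolate as in step 3 (KN(SiMe3)2, Me2SO4) should give di-tert-butyl 3,3'-[(Z)-1,2-dimethoxyethene-1,2-diyl]bis(6-chloroindole-1-carboxylate) F2; the E isomer is equally usable because light interconverts the two. NaOMe in MeOH should remove both carbamates and give 3,3'-[(Z)-1,2-dimethoxyethene-1,2-diyl]bis(6-chloro-1H-indole) F3. Stilbene-type oxidative photocyclization (Mallory reaction: hν, I2, propylene oxide, THF/benzene), as used for bis(indol-3-yl)ethenes, should then join C11a to C11b and give 15 directly.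

2. Step 7. The 3-bromo-2-lithio species 11 may eliminate LiBr or scramble its halogen, and the diisopropylamine present may consume N2O4 and return acid that protonates 11, so that nitration is inefficient. The fallback sets out from 1 (with 4) and returns at 12; it installs the nitro group on a bromine-free lithioindole with an amine-free base and brings in bromine afterwards by electrophilic substitution. Boc2O/DMAP should convert 1 into tert-butyl 6-chloroindole-1-carboxylate F4. C2-lithiation with t-BuLi (THF, −78 °C) and inverse addition to N2O4 at −110 °C should give tert-butyl 6-chloro-2-nitroindole-1-carboxylate F5. CF3CO2H should remove the carbamate to give 6-chloro-2-nitro-1H-indole F6. NBS in DMF should brominate C3, still the enamine-type carbon, to give 3-bromo-6-chloro-2-nitro-1H-indole F7, and Boc2O/DMAP should return 12.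

3. Step 3. The enolate 6 may be methylated on carbon instead of oxygen, or may attack the carbamate of a second molecule (Boc transfer), which would lower the supply of 7. The fallback sets out from 5 and returns at 7; it replaces enolate alkylation by ketal formation and elimination. HC(OMe)3, MeOH and catalytic TsOH should give the dimethyl ketal tert-butyl 6-chloro-3-(1,1,2-trimethoxyethyl)indole-1-carboxylate F8. Me3SiOTf with iPr2NEt (CH2Cl2, −20 °C → rt; Gassman-type ketal-to-enol-ether elimination) should then remove one methanol and give 7. The Z isomer (indolyl cis to hydrogen, the two methoxy groups cis) is expected to predominate after equilibration and is separated from any E isomer on base-treated silica.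

**Further compounds**
F1 | step 8 | di-tert-butyl 3,3'-(1-methoxy-2-oxoethane-1,2-diyl)bis(6-chloroindole-1-carboxylate), racemic | COC(C(=O)c1cn(C(=O)OC(C)(C)C)c2cc(Cl)ccc12)c1cn(C(=O)OC(C)(C)C)c2cc(Cl)ccc12
F2 | step 8 | di-tert-butyl 3,3'-[(Z)-1,2-dimethoxyethene-1,2-diyl]bis(6-chloroindole-1-carboxylate) | CO/C(=C(\OC)c1cn(C(=O)OC(C)(C)C)c2cc(Cl)ccc12)c1cn(C(=O)OC(C)(C)C)c2cc(Cl)ccc12
F3 | step 8 | 3,3'-[(Z)-1,2-dimethoxyethene-1,2-diyl]bis(6-chloro-1H-indole) | CO/C(=C(\OC)c1c[nH]c2cc(Cl)ccc12)c1c[nH]c2cc(Cl)ccc12
F4 | step 7 | tert-butyl 6-chloroindole-1-carboxylate | CC(C)(C)OC(=O)n1ccc2ccc(Cl)cc21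
F5 | step 7 | tert-butyl 6-chloro-2-nitroindole-1-carboxylate | CC(C)(C)OC(=O)n1c([N+](=O)[O-])cc2ccc(Cl)cc21
F6 | step 7 | 6-chloro-2-nitro-1H-indole | O=[N+]([O-])c1cc2ccc(Cl)cc2[nH]1
F7 | step 7 | 3-bromo-6-chloro-2-nitro-1H-indole | O=[N+]([O-])c1[nH]c2cc(Cl)ccc2c1Br
F8 | step 3 | tert-butyl 6-chloro-3-(1,1,2-trimethoxyethyl)indole-1-carboxylate | COCC(OC)(OC)c1cn(C(=O)OC(C)(C)C)c2cc(Cl)ccc12
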